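The route rests on reading the dihydrofuran ring (O1, C2, C3, C3a, C7a) with its C3 hydroxymethyl branch as a chroman-4-one ring that has expelled its carbonyl carbon C4, this carbon surviving as the C3 substituent. Photochemical Wolff rearrangement of 3-diazoflavanone 10 does this in one operation: C4a of the fused benzo ring (ring A) shifts from C4 to C3, the pyranone contracts, and methanol traps the ketene, kinetic protonation placing the ester cis to the C2 aryl group. The precursor carries C2 from a catalytic asymmetric conjugate arylation of a chromone; the furofuran is afterwards assembled on the C5 ester carbon by an auxiliary-controlled conjugate addition–aldol sequence.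

Key step: step 7

Remark: the target SMILES encodes a 2,3-cis dihydrobenzofuran (2S,3S) and a diequatorial furofuran (1S,3aR,4S,6aR); the route is planned for exactly this isomer.
Remark: (R)-t-BuPyOx is assumed, by analogy with the sense of induction on cyclic enones, to give the 2S flavanone; if the opposite sense is found, the (S)-ligand is used.
Remark: compounds 1, 7, 17 and 19 are taken as commercially available.
Abbreviations used in names: ArG = 4-(benzyloxy)-3-methoxyphenyl; ArS = 4-(benzyloxy)-3,5-dimethoxyphenyl; Men = (1R,2S,5R)-2-isopropyl-5-methylcyclohexyl; BFsi = (2S,3S)-2-ArG-3-{[(tert-butyldimethylsilyl)oxy]methyl}-7-methoxy-2,3-dihydro-1-benzofuran-5-yl (2,3-cis).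

Step 1
Reactants: 1 methyl vanillate
Product: 2 methyl 4-hydroxy-3-iodo-5-methoxybenzoate
Conditions: NIS, TsOH (10 mol%), MeCN, rt
Reagents that add atoms: N-iodosuccinimide, O=C1CCC(=O)N1I
Why: Electrophilic aromatic iodination, directed by the phenol to C5, its only free ortho position (the para position carries the ester).

Step 2
Reactants: 2 methyl 4-hydroxy-3-iodo-5-methoxybenzoate
Product: 4 methyl 3-acetyl-4-hydroxy-5-methoxybenzoate, via enol ether 3 (not isolated)
Conditions: Bu3SnC(OEt)=CH2, Pd(PPh3)2Cl2 (5 mol%), dioxane, 100 °C; then 1 M HCl, THF, rt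
Reagents that add atoms: tributyl(1-ethoxyvinyl)stannane, CCCC[Sn](CCCC)(CCCC)C(=C)OCC; water, O
Why: Stille coupling of the aryl iodide with a 1-ethoxyvinyl stannane as acetyl equivalent, then acid hydrolysis of the enol ether to the methyl ketone; the free phenol and the ester are tolerated.

Step 3
Reactants: 4 methyl 3-acetyl-4-hydroxy-5-methoxybenzoate
Product: 6 methyl 8-methoxy-4-oxo-4H-chromene-6-carboxylate, via enaminone 5 (not isolated)
Conditions: Me2NCH(OMe)2, toluene, 100 °C; then conc. HCl, CH2Cl2, rt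
Reagents that add atoms: N,N-dimethylformamide dimethyl acetal, COC(OC)N(C)C
Why: Condensation of the acetyl methyl group with the formamide acetal gives the enaminone, and acid then drives conjugate addition of the phenol and loss of dimethylamine, the standard chromone synthesis from 2-hydroxyacetophenones.

Step 4
Reactants: 6 methyl 8-methoxy-4-oxo-4H-chromene-6-carboxylate; 7 [4-(benzyloxy)-3-methoxyphenyl]boronic acid
Product: 8 methyl (2S)-2-[4-(benzyloxy)-3-methoxyphenyl]-8-methoxy-4-oxochromane-6-carboxylate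
Conditions: Pd(OCOCF3)2 (5 mol%), (R)-t-BuPyOx (6 mol%), NH4PF6 (30 mol%), H2O (5 equiv), ClCH2CH2Cl, 60 °C
Reagents that add atoms: none
Why: Palladium-catalysed asymmetric conjugate addition of an arylboronic acid to a chromone: transmetalation gives an aryl–palladium species that adds across C2=C3 on the face left open by the tert-butyl oxazoline ligand, and protonolysis of the palladium enolate releases the flavanone with C2 set as S by catalyst control.

Step 5
Reactants: 8 methyl (2S)-2-[4-(benzyloxy)-3-methoxyphenyl]-8-methoxy-4-oxochromane-6-carboxylate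
Product: 9 methyl (2R)-2-[4-(benzyloxy)-3-methoxyphenyl]-3-(hydroxyimino)-8-methoxy-4-oxochromane-6-carboxylate
Conditions: isoamyl nitrite, HCl (4 M in dioxane, cat.), THF, 0 °C
Reagents that add atoms: isoamyl nitrite, CC(C)CCON=O
Why: Acid-catalysed α-nitrosation of the ketone through its enol at C3, the only enolisable position, followed by tautomerisation to the oxime; acidic instead of basic conditions avoid retro-oxa-Michael opening of the flavanone, which would racemise C2 (the descriptor changes to R only because C3 now outranks the aryl group).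

Step 6
Reactants: 9 methyl (2R)-2-[4-(benzyloxy)-3-methoxyphenyl]-3-(hydroxyimino)-8-methoxy-4-oxochromane-6-carboxylate
Product: 10 methyl (2R)-2-[4-(benzyloxy)-3-methoxyphenyl]-3-diazo-8-methoxy-4-oxochromane-6-carboxylate
Conditions: aq. NH3, NaOCl, NaOH (1 equiv), THF/H2O, 0 °C
Reagents that add atoms: chloramine (made in the flask from aqueous NH3 and NaOCl), NCl
Why: Forster reaction: the oximate nitrogen is aminated by chloramine and loss of water gives the α-diazo ketone; C3 is sp2 throughout, so the flavanone cannot ring-open by β-elimination and C2 is retained.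

Step 7
Reactants: 10 methyl (2R)-2-[4-(benzyloxy)-3-methoxyphenyl]-3-diazo-8-methoxy-4-oxochromane-6-carboxylate
Product: 13 dimethyl (2S,3R)-2-[4-(benzyloxy)-3-methoxyphenyl]-7-methoxy-2,3-dihydro-1-benzofuran-3,5-dicarboxylate, via ketene 11 (not isolated), via ester enol 12 (not isolated)
Conditions: hν (365 nm), degassed MeOH/THF (4:1), −20 °C
Reagents that add atoms: methanol, CO
Why: Irradiation of the ring-locked s-cis α-diazo ketone expels N2 in concert with a 1,2-shift of C4a (the ring A carbon on the carbonyl group) from C4 to C3, forming the C3–C3a bond and ketene 11 exocyclic to the new ring (photochemical Wolff rearrangement), and methanol adds to the ketene to give ester enol 12, which tautomerises to 13. The closest known chemistry is the photochemical Wolff ring contraction of benzo-fused cyclic α-diazo ketones with alcohol trapping, as in 2-diazo-1-indanone going to benzocyclobutene carboxylates. The five-membered ring O1–C2–C3–C3a–C7a is not closed by a cyclisation: it results from contraction of the six-membered pyranone, C4 being pushed out to become the exocyclic ester carbon. The new stereocentre C3 is set by substrate control from C2: the planar ester enol is protonated on the face anti to the C2 aryl group, which leaves the ester cis to that aryl group (2S,3R), while C2 itself is not touched. The step needs migration of the aryl carbon instead of a carbene-type 1,2-hydride shift from C2 or O–H insertion into methanol, which the fixed s-cis geometry and direct, catalyst-free irradiation favour, and it needs kinetic protonation without later epimerisation, which neutral base-free methanol at low temperature and prompt reduction in step 8 secure.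

Step 8
Reactants: 13 dimethyl (2S,3R)-2-[4-(benzyloxy)-3-methoxyphenyl]-7-methoxy-2,3-dihydro-1-benzofuran-3,5-dicarboxylate
Product: 14 [(2S,3S)-2-[4-(benzyloxy)-3-methoxyphenyl]-7-methoxy-2,3-dihydro-1-benzofuran-3,5-diyl]dimethanol
Conditions: i-Bu2AlH (6 equiv), CH2Cl2, −78 to −20 °C; aq. KNaC4H4O6 work-up
Reagents that add atoms: none
Why: Hydride reduction of both methyl esters to primary alcohols with the Lewis-acidic, weakly basic i-Bu2AlH at low temperature, so that the cis ester at C3 is reduced before it can enolise and epimerise; after reduction C3 is no longer epimerisable.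

Step 9
Reactants: 14 [(2S,3S)-2-[4-(benzyloxy)-3-methoxyphenyl]-7-methoxy-2,3-dihydro-1-benzofuran-3,5-diyl]dimethanol
Product: 15 (2S,3S)-2-[4-(benzyloxy)-3-methoxyphenyl]-3-(hydroxymethyl)-7-methoxy-2,3-dihydro-1-benzofuran-5-carbaldehyde
Conditions: MnO2 (activated, excess), CH2Cl2, rt
Reagents that add atoms: none
Why: Chemoselective MnO2 oxidation of the benzylic alcohol at C5 to the aldehyde; the aliphatic primary alcohol on C3 is not activated and is left.

Step 10
Reactants: 15 (2S,3S)-2-[4-(benzyloxy)-3-methoxyphenyl]-3-(hydroxymethyl)-7-methoxy-2,3-dihydro-1-benzofuran-5-carbaldehyde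
Product: 16 (2S,3S)-2-[4-(benzyloxy)-3-methoxyphenyl]-3-{[(tert-butyldimethylsilyl)oxy]methyl}-7-methoxy-2,3-dihydro-1-benzofuran-5-carbaldehyde
Conditions: TBSCl, imidazole, DMF, 0 °C to rt
Reagents that add atoms: tert-butyldimethylsilyl chloride, CC(C)(C)[Si](C)(C)Cl
Why: Standard silylation of the remaining primary alcohol, which would otherwise quench the lactone enolate in step 12.

Step 11
Reactants: 17 4-(benzyloxy)-3,5-dimethoxybenzaldehyde
Product: 18 2-[4-(benzyloxy)-3,5-dimethoxyphenyl]-1,3-dithiane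
Conditions: HS(CH2)3SH, BF3·OEt2 (cat.), CH2Cl2, 0 °C to rt
Reagents that add atoms: propane-1,3-dithiol, SCCCS
Why: Lewis acid-catalysed dithioacetalisation turns the aldehyde into an acyl-anion equivalent.

Step 12
Reactants: 18 2-[4-(benzyloxy)-3,5-dimethoxyphenyl]-1,3-dithiane; 19 (5R)-5-(MenO)furan-2(5H)-one; 16 (2S,3S)-2-[4-(benzyloxy)-3-methoxyphenyl]-3-{[(tert-butyldimethylsilyl)oxy]methyl}-7-methoxy-2,3-dihydro-1-benzofuran-5-carbaldehyde
Product: 22 (3S,4R,5R)-4-(2-ArS-1,3-dithian-2-yl)-3-[BFsi(hydroxy)methyl]-5-(MenO)dihydrofuran-2(3H)-one, via lithiated dithiane 20 (not isolated), via lithium enolate 21 (not isolated)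
Conditions: 18, n-BuLi, THF, −78 °C; then 19, −78 °C; then 16, −78 °C; aq. NH4Cl
Reagents that add atoms: none
Why: Tandem conjugate addition–aldol reaction on a γ-alkoxybutenolide: the lithiated dithiane adds 1,4 to 19 anti to the menthyloxy group (sets C4 as R), and the resulting lactone enolate adds to aldehyde 16 anti to the bulky dithianyl group (sets C3 as S, 3,4-trans); the carbinol centre forms as an epimer mixture, which is of no consequence because it is planarised in step 16.

Step 13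
Reactants: 22 (3S,4R,5R)-4-(2-ArS-1,3-dithian-2-yl)-3-[BFsi(hydroxy)methyl]-5-(MenO)dihydrofuran-2(3H)-one
Product: 23 (3S,4R,5R)-4-[4-(benzyloxy)-3,5-dimethoxybenzoyl]-3-[BFsi(hydroxy)methyl]-5-(MenO)dihydrofuran-2(3H)-one
Conditions: Hg(ClO4)2, CaCO3, THF/H2O (5:1), 0 °C
Reagents that add atoms: water, O
Why: Mercury-assisted hydrolysis of the dithioacetal to the aryl ketone under CaCO3 buffering, neutral conditions that spare the silyl ether, the menthyl acetal, the lactone and the cis-dihydrobenzofuran; no stereocentre is formed.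

Step 14
Reactants: 23 (3S,4R,5R)-4-[4-(benzyloxy)-3,5-dimethoxybenzoyl]-3-[BFsi(hydroxy)methyl]-5-(MenO)dihydrofuran-2(3H)-one
Product: 24 (2R,3R)-1-BFsi-4-ArS-2,3-bis(hydroxymethyl)butane-1,4-diol
Conditions: LiAlH4, THF, 0 °C to rt
Reagents that add atoms: none
Why: Hydride reduction: LiAlH4 reduces the ketone and the lactone, and the γ-menthyloxy lactol that results collapses with loss of menthoxide to an aldehyde that is reduced in turn; the two backbone stereocentres (2R,3R) are untouched and the new carbinol centre may form as a mixture.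

Step 15
Reactants: 24 (2R,3R)-1-BFsi-4-ArS-2,3-bis(hydroxymethyl)butane-1,4-diol
Product: 25 (2R,3R)-1-BFsi-4-ArS-2,3-bis{[(tert-butyldimethylsilyl)oxy]methyl}butane-1,4-diol
Conditions: TBSCl (2.2 equiv), imidazole, CH2Cl2/DMF, −20 to 0 °C
Reagents that add atoms: tert-butyldimethylsilyl chloride, CC(C)(C)[Si](C)(C)Cl
Why: Sterically controlled silylation: TBSCl reacts with the two primary hydroxyls far faster than with the hindered secondary benzylic ones, leaving only the benzylic alcohols free for activation.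

Step 16
Reactants: 25 (2R,3R)-1-BFsi-4-ArS-2,3-bis{[(tert-butyldimethylsilyl)oxy]methyl}butane-1,4-diol
Product: 27 [(2S,3S)-2-ArG-5-[(1S,3aR,4S,6aR)-4-ArS-tetrahydro-1H,3H-furo[3,4-c]furan-1-yl]-7-methoxy-2,3-dihydro-1-benzofuran-3-yl]methanol, via bis-mesylate 26 (not isolated)
Conditions: MsCl (2.5 equiv), Et3N, CH2Cl2, −40 to 0 °C; then TBAF (5 equiv), THF, 0 °C to rt
Reagents that add atoms: none
Why: Sulfonylation of the two para-alkoxybenzylic alcohols gives mesylates that ionise readily to ion pairs, and fluoride then unmasks the 1,4-related primary oxygens, which close both tetrahydrofuran rings by 5-exo etherification (Williamson-type ring closure on benzylic sulfonates, as in mesyl chloride cyclisations of 1,4-diaryl-1,4-diols); because the benzylic carbons are planar when the C–O bonds form, both carbinol epimers converge and each aryl group takes the exo position trans to the adjacent ring bond (1S and 4S), while the absence of acid leaves the ionisable C2–O1 bond and the cis configuration of the dihydrobenzofuran untouched.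

Step 17
Reactants: 27 [(2S,3S)-2-ArG-5-[(1S,3aR,4S,6aR)-4-ArS-tetrahydro-1H,3H-furo[3,4-c]furan-1-yl]-7-methoxy-2,3-dihydro-1-benzofuran-3-yl]methanol
Product: 28 4-[(1S,3aR,4S,6aR)-4-[(2S,3S)-2-(4-hydroxy-3-methoxyphenyl)-3-(hydroxymethyl)-7-methoxy-2,3-dihydro-1-benzofuran-5-yl]tetrahydro-1H,3H-furo[3,4-c]furan-1-yl]-2,6-dimethoxyphenol
Conditions: H2 (1 atm), 10% Pd/C, EtOAc, rt
Reagents that add atoms: none
Why: Catalytic hydrogenolysis of the two aryl benzyl ethers, which are cleaved much faster than the cyclic benzylic ethers of the furofuran and the dihydrobenzofuran under neutral conditions; the phenols are unmasked last so that no base or acid meets the para-hydroxybenzyl ethers.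

Compound list
1 | methyl vanillate (methyl 4-hydroxy-3-methoxybenzoate) | COC(=O)c1ccc(O)c(OC)c1 | starting material
2 | methyl 4-hydroxy-3-iodo-5-methoxybenzoate | COC(=O)c1cc(I)c(O)c(OC)c1 | intermediate
3 | methyl 3-(1-ethoxyethenyl)-4-hydroxy-5-methoxybenzoate (enol ether, not isolated) | COC(=O)c1cc(OC)c(O)c(C(=C)OCC)c1 | intermediate
4 | methyl 3-acetyl-4-hydroxy-5-methoxybenzoate | COC(=O)c1cc(OC)c(O)c(C(C)=O)c1 | intermediate
5 | methyl 3-[(2E)-3-(dimethylamino)prop-2-enoyl]-4-hydroxy-5-methoxybenzoate (enaminone, not isolated) | COC(=O)c1cc(OC)c(O)c(C(=O)/C=C/N(C)C)c1 | intermediate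
6 | methyl 8-methoxy-4-oxo-4H-chromene-6-carboxylate | COC(=O)c1cc(OC)c2occc(=O)c2c1 | intermediate
7 | [4-(benzyloxy)-3-methoxyphenyl]boronic acid | COc1cc(B(O)O)ccc1OCc1ccccc1 | starting material
8 | methyl (2S)-2-[4-(benzyloxy)-3-methoxyphenyl]-8-methoxy-4-oxochromane-6-carboxylate | COc1cc([C@H]2Oc3c(OC)cc(C(=O)OC)cc3C(=O)C2)ccc1OCc1ccccc1 | intermediate
9 | methyl (2R)-2-[4-(benzyloxy)-3-methoxyphenyl]-3-(hydroxyimino)-8-methoxy-4-oxochromane-6-carboxylate (oxime geometry not defined) | COc1cc([C@H]2Oc3c(OC)cc(C(=O)OC)cc3C(=O)C2=NO)ccc1OCc1ccccc1 | intermediate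
10 | methyl (2R)-2-[4-(benzyloxy)-3-methoxyphenyl]-3-diazo-8-methoxy-4-oxochromane-6-carboxylate (precursor of the key step) | COc1cc([C@H]2Oc3c(OC)cc(C(=O)OC)cc3C(=O)C2=[N+]=[N-])ccc1OCc1ccccc1 | intermediate
11 | methyl (2R)-2-[4-(benzyloxy)-3-methoxyphenyl]-7-methoxy-3-(oxomethylidene)-2,3-dihydro-1-benzofuran-5-carboxylate (ketene, not isolated) | COc1cc([C@H]2Oc3c(OC)cc(C(=O)OC)cc3C2=C=O)ccc1OCc1ccccc1 | intermediate
12 | methyl (2R)-2-[4-(benzyloxy)-3-methoxyphenyl]-3-[hydroxy(methoxy)methylidene]-7-methoxy-2,3-dihydro-1-benzofuran-5-carboxylate (ester enol, not isolated) | COc1cc([C@H]2Oc3c(OC)cc(C(=O)OC)cc3C2=C(O)OC)ccc1OCc1ccccc1 | intermediate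
13 | dimethyl (2S,3R)-2-[4-(benzyloxy)-3-methoxyphenyl]-7-methoxy-2,3-dihydro-1-benzofuran-3,5-dicarboxylate (2,3-cis; product of the key step) | COc1cc([C@H]2Oc3c(OC)cc(C(=O)OC)cc3[C@H]2C(=O)OC)ccc1OCc1ccccc1 | intermediate
14 | [(2S,3S)-2-[4-(benzyloxy)-3-methoxyphenyl]-7-methoxy-2,3-dihydro-1-benzofuran-3,5-diyl]dimethanol (cis) | COc1cc([C@H]2Oc3c(OC)cc(CO)cc3[C@H]2CO)ccc1OCc1ccccc1 | intermediate
15 | (2S,3S)-2-[4-(benzyloxy)-3-methoxyphenyl]-3-(hydroxymethyl)-7-methoxy-2,3-dihydro-1-benzofuran-5-carbaldehyde | COc1cc([C@H]2Oc3c(OC)cc(C=O)cc3[C@H]2CO)ccc1OCc1ccccc1 | intermediate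
16 | (2S,3S)-2-[4-(benzyloxy)-3-methoxyphenyl]-3-{[(tert-butyldimethylsilyl)oxy]methyl}-7-methoxy-2,3-dihydro-1-benzofuran-5-carbaldehyde | COc1cc([C@H]2Oc3c(OC)cc(C=O)cc3[C@H]2CO[Si](C)(C)C(C)(C)C)ccc1OCc1ccccc1 | intermediate
17 | 4-(benzyloxy)-3,5-dimethoxybenzaldehyde | COc1cc(C=O)cc(OC)c1OCc1ccccc1 | starting material
18 | 2-[4-(benzyloxy)-3,5-dimethoxyphenyl]-1,3-dithiane | COc1cc(C2SCCCS2)cc(OC)c1OCc1ccccc1 | intermediate
19 | (5R)-5-{[(1R,2S,5R)-2-isopropyl-5-methylcyclohexyl]oxy}furan-2(5H)-one | O=C1C=C[C@H](O[C@@H]2C[C@H](C)CC[C@H]2C(C)C)O1 | starting material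
20 | 2-lithio-2-[4-(benzyloxy)-3,5-dimethoxyphenyl]-1,3-dithiane (not isolated) | COc1cc(C2([Li])SCCCS2)cc(OC)c1OCc1ccccc1 | intermediate
21 | lithium (4R,5R)-4-(2-ArS-1,3-dithian-2-yl)-5-(MenO)-4,5-dihydrofuran-2-olate (lactone enolate, not isolated) | [Li]OC1=C[C@@H](C2(c3cc(OC)c(OCc4ccccc4)c(OC)c3)SCCCS2)[C@H](O[C@@H]2C[C@H](C)CC[C@H]2C(C)C)O1 | intermediate
22 | (3S,4R,5R)-4-(2-ArS-1,3-dithian-2-yl)-3-[BFsi(hydroxy)methyl]-5-(MenO)dihydrofuran-2(3H)-one (carbinol epimers) | COc1cc([C@H]2Oc3c(OC)cc(C(O)[C@H]4C(=O)O[C@@H](O[C@@H]5C[C@H](C)CC[C@H]5C(C)C)[C@@H]4C6(c7cc(OC)c(OCc8ccccc8)c(OC)c7)SCCCS6)cc3[C@H]2CO[Si](C)(C)C(C)(C)C)ccc1OCc1ccccc1 | intermediate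
23 | (3S,4R,5R)-4-[4-(benzyloxy)-3,5-dimethoxybenzoyl]-3-[BFsi(hydroxy)methyl]-5-(MenO)dihydrofuran-2(3H)-one (carbinol epimers) | COc1cc([C@H]2Oc3c(OC)cc(C(O)[C@H]4C(=O)O[C@@H](O[C@@H]5C[C@H](C)CC[C@H]5C(C)C)[C@@H]4C(=O)c6cc(OC)c(OCc7ccccc7)c(OC)c6)cc3[C@H]2CO[Si](C)(C)C(C)(C)C)ccc1OCc1ccccc1 | intermediate
24 | (2R,3R)-1-BFsi-4-ArS-2,3-bis(hydroxymethyl)butane-1,4-diol (both carbinol carbons as epimer mixtures) | COc1cc([C@H]2Oc3c(OC)cc(C(O)[C@@H](CO)[C@H](CO)C(O)c4cc(OC)c(OCc5ccccc5)c(OC)c4)cc3[C@H]2CO[Si](C)(C)C(C)(C)C)ccc1OCc1ccccc1 | intermediate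
25 | (2R,3R)-1-BFsi-4-ArS-2,3-bis{[(tert-butyldimethylsilyl)oxy]methyl}butane-1,4-diol | COc1cc([C@H]2Oc3c(OC)cc(C(O)[C@@H](CO[Si](C)(C)C(C)(C)C)[C@H](CO[Si](C)(C)C(C)(C)C)C(O)c4cc(OC)c(OCc5ccccc5)c(OC)c4)cc3[C@H]2CO[Si](C)(C)C(C)(C)C)ccc1OCc1ccccc1 | intermediate
26 | (2R,3R)-1-BFsi-4-ArS-2,3-bis{[(tert-butyldimethylsilyl)oxy]methyl}butane-1,4-diyl dimethanesulfonate (not isolated) | COc1cc([C@H]2Oc3c(OC)cc(C(OS(C)(=O)=O)[C@@H](CO[Si](C)(C)C(C)(C)C)[C@H](CO[Si](C)(C)C(C)(C)C)C(OS(C)(=O)=O)c4cc(OC)c(OCc5ccccc5)c(OC)c4)cc3[C@H]2CO[Si](C)(C)C(C)(C)C)ccc1OCc1ccccc1 | intermediate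
27 | [(2S,3S)-2-ArG-5-[(1S,3aR,4S,6aR)-4-ArS-tetrahydro-1H,3H-furo[3,4-c]furan-1-yl]-7-methoxy-2,3-dihydro-1-benzofuran-3-yl]methanol | COc1cc([C@H]2Oc3c(OC)cc([C@H]4OC[C@H]5[C@@H]4CO[C@@H]5c4cc(OC)c(OCc5ccccc5)c(OC)c4)cc3[C@H]2CO)ccc1OCc1ccccc1 | intermediate
28 | 4-[(1S,3aR,4S,6aR)-4-[(2S,3S)-2-(4-hydroxy-3-methoxyphenyl)-3-(hydroxymethyl)-7-methoxy-2,3-dihydro-1-benzofuran-5-yl]tetrahydro-1H,3H-furo[3,4-c]furan-1-yl]-2,6-dimethoxyphenol (CNP0126146.1) | COc1cc([C@H]2Oc3c(OC)cc([C@H]4OC[C@H]5[C@@H]4CO[C@@H]5c4cc(OC)c(O)c(OC)c4)cc3[C@H]2CO)ccc1O | target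

Total step count: 17.
Longest linear sequence: 16 steps (steps 1–10 and 12–17; step 11 is a one-step side branch).

Steps most likely to fail

Step 7. Loss of nitrogen may lead to a carbene-type 1,2-hydride shift from C2 (giving the flavone) or to insertion into the O–H bond of methanol instead of ring contraction, and non-kinetic protonation or later enolisation may erode the cis configuration at C3. The fallback makes the cis ester by a rhodium carbenoid C–H insertion, whose concerted transition state gives the cis isomer directly. It sets out from iodide 2. O-Alkylation with 4-(benzyloxy)-3-methoxybenzyl chloride (K2CO3, DMF) would give methyl 4-{[4-(benzyloxy)-3-methoxyphenyl]methoxy}-3-iodo-5-methoxybenzoate F1. Coupling with methyl diazoacetate under zerovalent palladium catalysis (Pd(PPh3)4, Ag2CO3, Et3N, toluene) would give methyl 4-{[4-(benzyloxy)-3-methoxyphenyl]methoxy}-3-(1-diazo-2-methoxy-2-oxoethyl)-5-methoxybenzoate F2. Rh2(S-PTTL)4 or its enantiomer, whichever gives (2S,3R), in toluene at −60 °C would insert the carbenoid into the benzylic ether C–H bond and come back to the route at 13.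

Step 12. The lactone enolate 21 may be protonated or may revert instead of adding to the hindered, electron-rich aldehyde 16, so that the valuable aldehyde is not consumed. The fallback exchanges the roles of the two aldehydes and sets out from 16. Dithioacetalisation (propane-1,3-dithiol, MgBr2·OEt2, Et2O) would give 2-BFsi-1,3-dithiane F3. n-BuLi would give 2-lithio-2-BFsi-1,3-dithiane F4, which adds to 19 to give lithium (4R,5R)-4-(2-BFsi-1,3-dithian-2-yl)-5-(MenO)-4,5-dihydrofuran-2-olate F5. Trapping with the inexpensive aldehyde 17 in excess would give (3S,4R,5R)-3-[ArS(hydroxy)methyl]-4-(2-BFsi-1,3-dithian-2-yl)-5-(MenO)dihydrofuran-2(3H)-one F6. Hg(ClO4)2 with CaCO3 would give (3S,4R,5R)-3-[ArS(hydroxy)methyl]-4-(BFsi-carbonyl)-5-(MenO)dihydrofuran-2(3H)-one F7, and LiAlH4 would come back to the route at tetraol 24. This is the same tetraol, because the 2,3-bis(hydroxymethyl) backbone forms with the same configuration whichever aryl group arrives as the dithiane.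

Step 16. The benzylic ion pairs may lose a proton to give styrenes, or be captured by an aryl ring or from the endo face, because the silyl ether oxygens are slow nucleophiles. The fallback uses the free primary hydroxyls as nucleophiles in a classical acid-catalysed cyclodehydration and sets out from tetraol 24. Brief treatment with catalytic camphorsulfonic acid in CH2Cl2 at 0 °C would close both rings through the benzylic cations to give (2S,3S)-2-ArG-5-[(1S,3aR,4S,6aR)-4-ArS-tetrahydro-1H,3H-furo[3,4-c]furan-1-yl]-3-{[(tert-butyldimethylsilyl)oxy]methyl}-7-methoxy-2,3-dihydro-1-benzofuran F8, and TBAF in THF would come back to the route at 27. Since acid can also ionise C2–O1 of the dihydrobenzofuran, exposure would be kept short and the cis configuration checked.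

Further compounds
F1 | step 7 | methyl 4-{[4-(benzyloxy)-3-methoxyphenyl]methoxy}-3-iodo-5-methoxybenzoate | COC(=O)c1cc(I)c(OCc2ccc(OCc3ccccc3)c(OC)c2)c(OC)c1
F2 | step 7 | methyl 4-{[4-(benzyloxy)-3-methoxyphenyl]methoxy}-3-(1-diazo-2-methoxy-2-oxoethyl)-5-methoxybenzoate | COC(=O)C(=[N+]=[N-])c1cc(C(=O)OC)cc(OC)c1OCc1ccc(OCc2ccccc2)c(OC)c1
F3 | step 12 | 2-BFsi-1,3-dithiane | COc1cc([C@H]2Oc3c(OC)cc(C4SCCCS4)cc3[C@H]2CO[Si](C)(C)C(C)(C)C)ccc1OCc1ccccc1
F4 | step 12 | 2-lithio-2-BFsi-1,3-dithiane | COc1cc([C@H]2Oc3c(OC)cc(C4([Li])SCCCS4)cc3[C@H]2CO[Si](C)(C)C(C)(C)C)ccc1OCc1ccccc1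
F5 | step 12 | lithium (4R,5R)-4-(2-BFsi-1,3-dithian-2-yl)-5-(MenO)-4,5-dihydrofuran-2-olate | COc1cc([C@H]2Oc3c(OC)cc(C4([C@@H]5C=C(O[Li])O[C@H]5O[C@@H]6C[C@H](C)CC[C@H]6C(C)C)SCCCS4)cc3[C@H]2CO[Si](C)(C)C(C)(C)C)ccc1OCc1ccccc1
F6 | step 12 | (3S,4R,5R)-3-[ArS(hydroxy)methyl]-4-(2-BFsi-1,3-dithian-2-yl)-5-(MenO)dihydrofuran-2(3H)-one | COc1cc([C@H]2Oc3c(OC)cc(C4([C@H]5[C@H](O[C@@H]6C[C@H](C)CC[C@H]6C(C)C)OC(=O)[C@@H]5C(O)c5cc(OC)c(OCc6ccccc6)c(OC)c5)SCCCS4)cc3[C@H]2CO[Si](C)(C)C(C)(C)C)ccc1OCc1ccccc1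
F7 | step 12 | (3S,4R,5R)-3-[ArS(hydroxy)methyl]-4-(BFsi-carbonyl)-5-(MenO)dihydrofuran-2(3H)-one | COc1cc([C@H]2Oc3c(OC)cc(C(=O)[C@H]4[C@H](O[C@@H]5C[C@H](C)CC[C@H]5C(C)C)OC(=O)[C@@H]4C(O)c4cc(OC)c(OCc5ccccc5)c(OC)c4)cc3[C@H]2CO[Si](C)(C)C(C)(C)C)ccc1OCc1ccccc1
F8 | step 16 | (2S,3S)-2-ArG-5-[(1S,3aR,4S,6aR)-4-ArS-tetrahydro-1H,3H-furo[3,4-c]furan-1-yl]-3-{[(tert-butyldimethylsilyl)oxy]methyl}-7-methoxy-2,3-dihydro-1-benzofuran | COc1cc([C@H]2Oc3c(OC)cc([C@H]4OC[C@H]5[C@@H]4CO[C@@H]5c4cc(OC)c(OCc5ccccc5)c(OC)c4)cc3[C@H]2CO[Si](C)(C)C(C)(C)C)ccc1OCc1ccccc1
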